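The plan hinges on taking ring B' apart into two three-carbon pieces: C-1', C-2' and C-3' come from the CH2–CO–CH3 end of a butane-1,3-dione chain on ring A', and C-4', C-5' and C-6' (with its methyl) from methyl crotonate. This exploits the acyl-orcinol pattern of ring B': O-2' and O-4' are 1,3-related and the C-6' methyl flanks the ketone-bearing C-1'. A single Michael–Claisen annulation forms the C-1'–C-6' and C-3'–C-4' bonds and delivers the ring as a cyclohexane-1,3-dione; dehydrogenation then gives the arene. The precursor is the hexabenzylated diarylmethane in which the ring A–ring B benzophenone and the methylene bridge are already complete.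

Key step: step 11

Remark on the chemistry: 2,4-dihydroxy-6-methylbenzaldehyde and 1-(2,6-dihydroxy-4-methoxyphenyl)ethanone are taken as catalogue compounds. The β-triketones are drawn in the triketo form although they are largely enolised, so "trans" refers to that tautomer.

Remark on names: ring A carries ring B (2,4-dihydroxy-6-methylbenzoyl) and ring A' carries ring B'. "Ar" stands for 2,6-bis(benzyloxy)-3-{[2,4-bis(benzyloxy)-3-(2,4-bis(benzyloxy)-6-methylbenzoyl)-6-methoxyphenyl]methyl}-4-methoxyphenyl, that is, perbenzylated ring A' with rings A and B attached.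

Step 1
Reactants: 1 2,4-dihydroxy-6-methylbenzaldehyde
Product: 2 2,4-bis(benzyloxy)-6-methylbenzaldehyde
Conditions: BnBr (2.4 equiv), K2CO3, DMF, 60 °C
Reagents that add atoms: benzyl bromide, BrCc1ccccc1
Why: Williamson etherification of both phenoxides, the hydrogen-bonded 2-OH needing DMF and warmth, while the aldehyde is inert to carbonate.

Step 2
Reactants: 3 phloroglucinol
Product: 4 1,3,5-tris(methoxymethoxy)benzene
Conditions: MOMCl (3.6 equiv), i-Pr2NEt, CH2Cl2, 0 °C to rt
Reagents that add atoms: chloromethyl methyl ether, COCCl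
Why: O-alkylation of the phenol with a hard oxocarbenium-type electrophile under amine base gives the tris-acetal, C-alkylation being negligible with this reagent.

Step 3
Reactants: 4 1,3,5-tris(methoxymethoxy)benzene; 2 2,4-bis(benzyloxy)-6-methylbenzaldehyde
Product: 6 [2,4-bis(benzyloxy)-6-methylphenyl][2,4,6-tris(methoxymethoxy)phenyl]methanol (racemic), via aryllithium 5 (not isolated)
Conditions: n-BuLi, THF, 0 °C; then 2, −78 °C to rt; H2O
Reagents that add atoms: none
Why: Directed ortho-lithiation can give only one aryllithium because every ring C–H lies between two OMOM groups, and its 1,2-addition to the aldehyde forms the carbinol centre without control (racemic), a centre that step 4 removes.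

Step 4
Reactants: 6 [2,4-bis(benzyloxy)-6-methylphenyl][2,4,6-tris(methoxymethoxy)phenyl]methanol
Product: 7 [2,4-bis(benzyloxy)-6-methylphenyl][2,4,6-tris(methoxymethoxy)phenyl]methanone
Conditions: Dess–Martin periodinane, CH2Cl2, rt
Reagents that add atoms: none
Why: Dess–Martin oxidation of a secondary benzhydrol stops cleanly at the diaryl ketone and leaves acetals and benzyl ethers untouched.

Step 5
Reactants: 7 [2,4-bis(benzyloxy)-6-methylphenyl][2,4,6-tris(methoxymethoxy)phenyl]methanone
Product: 8 [2,4-bis(benzyloxy)-6-methylphenyl](2,4,6-trihydroxyphenyl)methanone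
Conditions: HCl (cat.), MeOH/THF, 50 °C
Reagents that add atoms: none
Why: Acid-catalysed acetal exchange with methanol removes the three MOM groups, whereas benzyl ethers and the diaryl ketone are stable to dilute acid.

Step 6
Reactants: 8 [2,4-bis(benzyloxy)-6-methylphenyl](2,4,6-trihydroxyphenyl)methanone
Product: 9 [2,4-bis(benzyloxy)-6-methylphenyl](2,6-dihydroxy-4-methoxyphenyl)methanone
Conditions: Me2SO4 (1.05 equiv), K2CO3, acetone, rt
Reagents that add atoms: dimethyl sulfate, COS(=O)(=O)OC
Why: Williamson methylation under stoichiometric control should take the 4-OH first, since it is para to the carbonyl, the most acidic, and the only hydroxyl neither hydrogen-bonded to nor flanked by the ketone.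

Step 7
Reactants: 9 [2,4-bis(benzyloxy)-6-methylphenyl](2,6-dihydroxy-4-methoxyphenyl)methanone
Product: 10 [2,4-bis(benzyloxy)-6-methylphenyl]{3-[(dimethylamino)methyl]-2,6-dihydroxy-4-methoxyphenyl}methanone
Conditions: Eschenmoser's salt (CH2=NMe2+ I−, 1.0 equiv), Et3N, CH2Cl2, 0 °C to rt
Reagents that add atoms: N,N-dimethylmethyleneiminium iodide, C=[N+](C)C.[I-]
Why: Mannich aminomethylation occurs at C-3 of ring A (C-3 and C-5 are equivalent and are the only phenol-activated C–H sites), and one equivalent of iminium salt should keep it to mono-substitution.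

Step 8
Reactants: 10 [2,4-bis(benzyloxy)-6-methylphenyl]{3-[(dimethylamino)methyl]-2,6-dihydroxy-4-methoxyphenyl}methanone; 11 1-(2,6-dihydroxy-4-methoxyphenyl)ethanone
Product: 13 1-[3-({3-[2,4-bis(benzyloxy)-6-methylbenzoyl]-2,4-dihydroxy-6-methoxyphenyl}methyl)-2,6-dihydroxy-4-methoxyphenyl]ethanone, via ortho-quinone methide 12 (not isolated)
Conditions: 11 (3 equiv), 1,4-dioxane, 100 °C, N2 sweep
Reagents that add atoms: none
Why: Thermal loss of dimethylamine from the Mannich base gives the ring A ortho-quinone methide, which is trapped in a Michael-type C-alkylation by C-3 of the excess acetophenone, the usual way to unsymmetrical methylene-bridged acylphloroglucinols.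

Step 9
Reactants: 13 1-[3-({3-[2,4-bis(benzyloxy)-6-methylbenzoyl]-2,4-dihydroxy-6-methoxyphenyl}methyl)-2,6-dihydroxy-4-methoxyphenyl]ethanone
Product: 14 1-Ar-ethanone (the tetra-O-benzyl ether of 13)
Conditions: BnBr (6 equiv), K2CO3, DMF, 70 °C
Reagents that add atoms: benzyl bromide, BrCc1ccccc1
Why: Fourfold Williamson benzylation, with DMF and warming to force the carbonyl-chelated hydroxyls, leaves no acidic O–H and removes the phenols that make the bridge labile.

Step 10
Reactants: 14 1-Ar-ethanone
Product: 15 1-Ar-butane-1,3-dione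
Conditions: NaH, EtOAc (excess), THF, reflux; then dilute HCl
Reagents that add atoms: ethyl acetate, CCOC(C)=O
Why: Crossed Claisen condensation of the only enolisable ketone with ethyl acetate is driven by formation of the sodium diketonate, as in the classical acetylation of phloracetophenone ethers.

Step 11
Reactants: 15 1-Ar-butane-1,3-dione; 16 methyl (E)-crotonate
Product: 18 racemic trans-4-(Ar-carbonyl)-5-methylcyclohexane-1,3-dione (4R*,5S*), via Michael adduct 17 (not isolated)
Conditions: NaOMe (3 equiv), 16 (3 equiv), MeOH/THF, reflux; then dilute HCl, 0 °C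
Reagents that add atoms: none
Why: Deprotonation of 15 between its two carbonyls gives a sodium diketonate that attacks the crotonate in conjugate fashion through C-2 of the butanedione chain, so the crotonate methyl ends up on the ring carbon next to the one carrying the ketone (adduct 17). Within 17 the terminal CH3CO group is the only enolisable position from which the ester can be reached through a six-membered transition state, and its enolate acylates itself on the ester carbonyl (6-exo-trig, Dieckmann-like Claisen closure) with loss of methoxide. The closest known reaction is the Michael–Claisen annulation of acetoacetates with crotonates that gives dihydro-orsellinates, here run on an aroylacetone. The ring product is at once deprotonated to a delocalised triketone enolate, and this acid–base sink is what lets the slow, reversible conjugate addition compete with methoxide-induced retro-Claisen cleavage of the diketone. The two new centres are set without external control: the aroyl-bearing carbon is enolisable and should settle in the trans arrangement that keeps aroyl and methyl apart, the material is racemic, and both centres disappear in step 12. The step needs C- rather than O-alkylation and acylation at the ester rather than at a ketone; this is secured by the soft diketonate–enoate pairing, by all phenols being benzylated (one acidic site, no chromone closure) and by the tetra-ortho-substituted A–B ketone being inert to methoxide.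

Step 12
Reactants: 18 racemic trans-4-(Ar-carbonyl)-5-methylcyclohexane-1,3-dione
Product: 20 Ar (2,4-dihydroxy-6-methylphenyl) ketone, via bromotrione 19 (not isolated)
Conditions: Br2 (1.0 equiv), DMF, 0 °C; then 80 °C
Reagents that add atoms: none
Why: Bromination–dehydrobromination, the aromatisation used for dihydro-resorcylates: the enolised triketone takes up bromine far faster than any alkoxyarene, the α-bromo-β-dicarbonyl isomers interconvert under HBr, and the isomer brominated at the aroyl-bearing carbon loses HBr towards C-5 and tautomerises to the resorcinol with no oxidant left for the diarylmethane CH2, erasing both stereocentres.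

Step 13
Reactants: 20 Ar (2,4-dihydroxy-6-methylphenyl) ketone
Product: 21 Ar [4-(benzyloxy)-2-hydroxy-6-methylphenyl] ketone
Conditions: BnBr (1.1 equiv), K2CO3, acetone, rt
Reagents that add atoms: benzyl bromide, BrCc1ccccc1
Why: Regioselective Williamson benzylation, since the 4'-OH is free and the more acidic while the 2'-OH is locked in a hydrogen bond to the ketone.

Step 14
Reactants: 21 Ar [4-(benzyloxy)-2-hydroxy-6-methylphenyl] ketone
Product: 22 Ar [4-(benzyloxy)-2-methoxy-6-methylphenyl] ketone (the hepta-O-benzyl ether of the target)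
Conditions: MeI (excess), K2CO3, DMF, 50 °C
Reagents that add atoms: iodomethane, CI
Why: Williamson methylation of the one remaining O–H, the chelated phenol, which excess iodomethane in DMF forces to completion.

Step 15
Reactants: 22 Ar [4-(benzyloxy)-2-methoxy-6-methylphenyl] ketone
Product: 23 target CNP0596095.0
Conditions: H2 (1 atm), 10% Pd/C, EtOAc/MeOH, rt
Reagents that add atoms: none
Why: Catalytic hydrogenolysis cleaves the seven benzyl ethers, while the hindered, hydrogen-bonded diaryl ketones and the diarylmethane should not be reduced at 1 atm and room temperature.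

Compound list
1 | 2,4-dihydroxy-6-methylbenzaldehyde | Cc1cc(O)cc(O)c1C=O | starting material
2 | 2,4-bis(benzyloxy)-6-methylbenzaldehyde | Cc1cc(OCc2ccccc2)cc(OCc2ccccc2)c1C=O | intermediate
3 | phloroglucinol (benzene-1,3,5-triol) | Oc1cc(O)cc(O)c1 | starting material
4 | 1,3,5-tris(methoxymethoxy)benzene | COCOc1cc(OCOC)cc(OCOC)c1 | intermediate
5 | 2,4,6-tris(methoxymethoxy)phenyllithium | [Li]c1c(OCOC)cc(OCOC)cc1OCOC | intermediate (not isolated)
6 | [2,4-bis(benzyloxy)-6-methylphenyl][2,4,6-tris(methoxymethoxy)phenyl]methanol, racemic | COCOc1cc(OCOC)c(C(O)c2c(C)cc(OCc3ccccc3)cc2OCc2ccccc2)c(OCOC)c1 | intermediate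
7 | [2,4-bis(benzyloxy)-6-methylphenyl][2,4,6-tris(methoxymethoxy)phenyl]methanone | COCOc1cc(OCOC)c(C(=O)c2c(C)cc(OCc3ccccc3)cc2OCc2ccccc2)c(OCOC)c1 | intermediate
8 | [2,4-bis(benzyloxy)-6-methylphenyl](2,4,6-trihydroxyphenyl)methanone | Oc1cc(O)c(C(=O)c2c(C)cc(OCc3ccccc3)cc2OCc2ccccc2)c(O)c1 | intermediate
9 | [2,4-bis(benzyloxy)-6-methylphenyl](2,6-dihydroxy-4-methoxyphenyl)methanone (A–B benzophenone) | COc1cc(O)c(C(=O)c2c(C)cc(OCc3ccccc3)cc2OCc2ccccc2)c(O)c1 | intermediate
10 | [2,4-bis(benzyloxy)-6-methylphenyl]{3-[(dimethylamino)methyl]-2,6-dihydroxy-4-methoxyphenyl}methanone (Mannich base) | COc1cc(O)c(C(=O)c2c(C)cc(OCc3ccccc3)cc2OCc2ccccc2)c(O)c1CN(C)C | intermediate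
11 | 1-(2,6-dihydroxy-4-methoxyphenyl)ethanone | CC(=O)c1c(O)cc(OC)cc1O | starting material
12 | ortho-quinone methide of ring A: 2-[2,4-bis(benzyloxy)-6-methylbenzoyl]-3-hydroxy-5-methoxy-6-methylidenecyclohexa-2,4-dien-1-one | C=C1C(=O)C(C(=O)c2c(C)cc(OCc3ccccc3)cc2OCc2ccccc2)=C(O)C=C1OC | intermediate (not isolated)
13 | 1-[3-({3-[2,4-bis(benzyloxy)-6-methylbenzoyl]-2,4-dihydroxy-6-methoxyphenyl}methyl)-2,6-dihydroxy-4-methoxyphenyl]ethanone | COc1cc(O)c(C(=O)c2c(C)cc(OCc3ccccc3)cc2OCc2ccccc2)c(O)c1Cc1c(OC)cc(O)c(C(C)=O)c1O | intermediate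
14 | 1-Ar-ethanone (hexabenzyl aryl methyl ketone) | COc1cc(OCc2ccccc2)c(C(=O)c2c(C)cc(OCc3ccccc3)cc2OCc2ccccc2)c(OCc2ccccc2)c1Cc1c(OC)cc(OCc2ccccc2)c(C(C)=O)c1OCc1ccccc1 | intermediate
15 | 1-Ar-butane-1,3-dione (ring A' aroylacetone, key-step precursor) | COc1cc(OCc2ccccc2)c(C(=O)c2c(C)cc(OCc3ccccc3)cc2OCc2ccccc2)c(OCc2ccccc2)c1Cc1c(OC)cc(OCc2ccccc2)c(C(=O)CC(C)=O)c1OCc1ccccc1 | intermediate
16 | methyl (E)-crotonate | C/C=C/C(=O)OC | starting material
17 | methyl 4-(Ar-carbonyl)-3-methyl-5-oxohexanoate (Michael adduct, diastereomer mixture) | COc1cc(OCc2ccccc2)c(C(=O)c2c(C)cc(OCc3ccccc3)cc2OCc2ccccc2)c(OCc2ccccc2)c1Cc1c(OC)cc(OCc2ccccc2)c(C(=O)C(C(C)=O)C(C)CC(=O)OC)c1OCc1ccccc1 | intermediate (not isolated)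
18 | racemic trans-4-(Ar-carbonyl)-5-methylcyclohexane-1,3-dione, 4R*,5S* (key-step product; one enantiomer drawn) | COc1cc(OCc2ccccc2)c(C(=O)c2c(C)cc(OCc3ccccc3)cc2OCc2ccccc2)c(OCc2ccccc2)c1Cc1c(OC)cc(OCc2ccccc2)c(C(=O)[C@H]2C(=O)CC(=O)C[C@@H]2C)c1OCc1ccccc1 | intermediate
19 | 4-(Ar-carbonyl)-4-bromo-5-methylcyclohexane-1,3-dione (racemic, relative configuration not defined) | COc1cc(OCc2ccccc2)c(C(=O)c2c(C)cc(OCc3ccccc3)cc2OCc2ccccc2)c(OCc2ccccc2)c1Cc1c(OC)cc(OCc2ccccc2)c(C(=O)C2(Br)C(=O)CC(=O)CC2C)c1OCc1ccccc1 | intermediate (not isolated)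
20 | Ar (2,4-dihydroxy-6-methylphenyl) ketone | COc1cc(OCc2ccccc2)c(C(=O)c2c(C)cc(OCc3ccccc3)cc2OCc2ccccc2)c(OCc2ccccc2)c1Cc1c(OC)cc(OCc2ccccc2)c(C(=O)c2c(C)cc(O)cc2O)c1OCc1ccccc1 | intermediate
21 | Ar [4-(benzyloxy)-2-hydroxy-6-methylphenyl] ketone | COc1cc(OCc2ccccc2)c(C(=O)c2c(C)cc(OCc3ccccc3)cc2OCc2ccccc2)c(OCc2ccccc2)c1Cc1c(OC)cc(OCc2ccccc2)c(C(=O)c2c(C)cc(OCc3ccccc3)cc2O)c1OCc1ccccc1 | intermediate
22 | Ar [4-(benzyloxy)-2-methoxy-6-methylphenyl] ketone | COc1cc(OCc2ccccc2)c(C(=O)c2c(C)cc(OCc3ccccc3)cc2OCc2ccccc2)c(OCc2ccccc2)c1Cc1c(OC)cc(OCc2ccccc2)c(C(=O)c2c(C)cc(OCc3ccccc3)cc2OC)c1OCc1ccccc1 | intermediate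
23 | CNP0596095.0 (no stereocentres) | COc1cc(O)c(C(=O)c2c(C)cc(O)cc2O)c(O)c1Cc1c(OC)cc(O)c(C(=O)c2c(C)cc(O)cc2OC)c1O | target

Total steps: 15. Longest linear sequence: 14 steps (phloroglucinol 3 to target 23, steps 2 to 15).

Steps most likely to fail

Step 11. The conjugate addition of the hindered diketonate to the weakly electrophilic crotonate may be too slow and too reversible, so that methoxide cleaves the diketone (retro-Claisen loss of the acetyl or aroyl group) before any ring closes. Fallback: from 15 the acceptor is changed to diethyl ethylidenemalonate (NaOEt, EtOH/THF), whose second ester should make the addition fast and hard to reverse. The Michael adduct F1 would close in the same pot, through the same acetyl-methyl enolate, to the annulated β-keto ester F2 (the dimedone-type sequence). Hot aqueous KOH, then acidification and gentle warming, would hydrolyse the ester to the β-keto acid F3 and decarboxylate it, which rejoins the route at 18.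

Step 12. Bromine may be passed on from the α-bromo triketone to the electron-rich alkoxyarene rings, or the hydrogen bromide released during the warm elimination stage may strip benzyl ethers that sit ortho to a carbonyl, leaving aromatisation incomplete. Ring bromide that slips through would be hydrogenolysed in step 15. Fallback: from 18 the triketone is O-silylated (TMSOTf, Et3N, CH2Cl2, 0 °C) to the bis(trimethylsilyl) dienol ether F4, a cyclohexa-1,3-diene that a quinone (DDQ, 0 °C) should dehydrogenate far faster than it attacks any benzylic C–H. This gives the aryl bis(trimethylsilyl) ether F5, and dilute HCl in THF removes the silyl groups and returns the route at 20.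

Step 8. Methylene exchange may scramble the coupling: the quinone methide can be trapped by a second molecule of its own precursor, or the cross product can fragment again under the amine at 100 °C, leading to the symmetric dimers. Fallback: the bridge is made by cationic Friedel–Crafts benzylation instead of through a quinone methide. From 11, Rieche formylation (Cl2CHOMe, TiCl4, CH2Cl2) would give 3-acetyl-2,4-dihydroxy-6-methoxybenzaldehyde F6, and benzylation (BnBr, K2CO3, DMF) the bis(benzyl) ether F7. NaBH4 at −20 °C should then reduce only the aldehyde, to the benzylic alcohol F8. Under catalytic TsOH in CH2Cl2 its trialkoxybenzyl cation would alkylate C-3 of 9 to give the diarylmethane F9, whose ring A' is already capped so that the bridge cannot be expelled from that side. Benzylation of the two ring A hydroxyls under the conditions of step 9 rejoins the route at 14.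

Further compounds
F1 | step 11 | diethyl 2-[3-(Ar-carbonyl)-4-oxopentan-2-yl]propanedioate (Michael adduct, diastereomer mixture) | COc1cc(OCc2ccccc2)c(C(=O)c2c(C)cc(OCc3ccccc3)cc2OCc2ccccc2)c(OCc2ccccc2)c1Cc1c(OC)cc(OCc2ccccc2)c(C(=O)C(C(C)=O)C(C)C(C(=O)OCC)C(=O)OCC)c1OCc1ccccc1
F2 | step 11 | ethyl 3-(Ar-carbonyl)-2-methyl-4,6-dioxocyclohexane-1-carboxylate (diastereomer mixture) | COc1cc(OCc2ccccc2)c(C(=O)c2c(C)cc(OCc3ccccc3)cc2OCc2ccccc2)c(OCc2ccccc2)c1Cc1c(OC)cc(OCc2ccccc2)c(C(=O)C2C(=O)CC(=O)C(C(=O)OCC)C2C)c1OCc1ccccc1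
F3 | step 11 | 3-(Ar-carbonyl)-2-methyl-4,6-dioxocyclohexane-1-carboxylic acid (diastereomer mixture) | COc1cc(OCc2ccccc2)c(C(=O)c2c(C)cc(OCc3ccccc3)cc2OCc2ccccc2)c(OCc2ccccc2)c1Cc1c(OC)cc(OCc2ccccc2)c(C(=O)C2C(=O)CC(=O)C(C(=O)O)C2C)c1OCc1ccccc1
F4 | step 12 | Ar [6-methyl-2,4-bis(trimethylsilyloxy)cyclohexa-1,3-dien-1-yl] ketone (racemic) | COc1cc(OCc2ccccc2)c(C(=O)c2c(C)cc(OCc3ccccc3)cc2OCc2ccccc2)c(OCc2ccccc2)c1Cc1c(OC)cc(OCc2ccccc2)c(C(=O)C2=C(O[Si](C)(C)C)C=C(O[Si](C)(C)C)CC2C)c1OCc1ccccc1
F5 | step 12 | Ar [6-methyl-2,4-bis(trimethylsilyloxy)phenyl] ketone | COc1cc(OCc2ccccc2)c(C(=O)c2c(C)cc(OCc3ccccc3)cc2OCc2ccccc2)c(OCc2ccccc2)c1Cc1c(OC)cc(OCc2ccccc2)c(C(=O)c2c(C)cc(O[Si](C)(C)C)cc2O[Si](C)(C)C)c1OCc1ccccc1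
F6 | step 8 | 3-acetyl-2,4-dihydroxy-6-methoxybenzaldehyde | CC(=O)c1c(O)cc(OC)c(C=O)c1O
F7 | step 8 | 3-acetyl-2,4-bis(benzyloxy)-6-methoxybenzaldehyde | CC(=O)c1c(OCc2ccccc2)cc(OC)c(C=O)c1OCc1ccccc1
F8 | step 8 | 1-[2,6-bis(benzyloxy)-3-(hydroxymethyl)-4-methoxyphenyl]ethanone | CC(=O)c1c(OCc2ccccc2)cc(OC)c(CO)c1OCc1ccccc1
F9 | step 8 | 1-[2,6-bis(benzyloxy)-3-({3-[2,4-bis(benzyloxy)-6-methylbenzoyl]-2,4-dihydroxy-6-methoxyphenyl}methyl)-4-methoxyphenyl]ethanone | COc1cc(O)c(C(=O)c2c(C)cc(OCc3ccccc3)cc2OCc2ccccc2)c(O)c1Cc1c(OC)cc(OCc2ccccc2)c(C(C)=O)c1OCc1ccccc1
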